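Ring A of corymbosin carries oxygen at C5, C7 and C8a and the acyl carbon C4 on C4a, the oxygenation that a Claisen-type polyketide cyclization leaves behind. Everything rests on cutting the C4a–C5 bond: a 4-methoxy-2-pyranone carrying a 2,4-dioxo-4-(3,4,5-trimethoxyphenyl)butyl chain at C6 acts as a masked tetraketide. Methoxide opens the lactone and the doubly activated methylene closes onto the new ester, so one operation builds ring A complete with the 7-methoxyl, two equivalent ortho phenols and the aroylacetyl chain. Two enolate acylations assemble the precursor, and acid-catalysed closure of ring C finishes the synthesis.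

Key step: step 3

Remarks on the chemistry:
- Labels C2 to C8a are flavone positions of the target; "chain C1 to C9" counts the open-chain ester 8 from its ester carbon.
- The 1,3-dicarbonyl compounds 7, 8 and 9 are drawn as keto forms, although they should exist largely as enols (9 partly as hemiketal 10).
- LiN(iPr)2 and Mg(OCH3)2 are assumed to be purchased solutions.

Step 1
Reactants: 1 4-methoxy-6-methyl-2H-pyran-2-one; 2 N-methoxy-N-methylacetamide
Product: 4 4-methoxy-6-(2-oxopropyl)-2H-pyran-2-one, via lithium dienolate 3 (not isolated)
Conditions: LiN(iPr)2 (1.1 equiv), THF, −78 °C; then 2 (1.2 equiv), −78 to −20 °C; 1 M aq. HCl, 0 °C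
Reagents that add atoms: none
Why: Deprotonation of the 6-methyl group gives the vinylogous ester anion 3, which reacts at its exocyclic carbon with the Weinreb amide to form a chelated tetrahedral adduct that cannot over-react and releases ketone 4 only on acidic quench (Weinreb ketone synthesis).

Step 2
Reactants: 4 4-methoxy-6-(2-oxopropyl)-2H-pyran-2-one; 5 methyl 3,4,5-trimethoxybenzoate
Product: 7 4-methoxy-6-[2,4-dioxo-4-(3,4,5-trimethoxyphenyl)butyl]-2H-pyran-2-one, via dilithium dianion 6 (not isolated)
Conditions: LiN(iPr)2 (3.2 equiv), THF, −78 to −30 °C; then 5 (1.0 equiv), −78 to 0 °C; 1 M aq. HCl to pH 3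
Reagents that add atoms: none
Why: Base removes first a proton of the doubly activated methylene and then one of the terminal methyl, and the more basic terminal carbanion of 6 attacks the ester in a crossed Claisen condensation, the third equivalent of base absorbing the acidity of the triketone formed (terminal-carbon acylation of a 1,3-dicarbonyl dianion).

Step 3
Reactants: 7 4-methoxy-6-[2,4-dioxo-4-(3,4,5-trimethoxyphenyl)butyl]-2H-pyran-2-one
Product: 9 1-(2,6-dihydroxy-4-methoxyphenyl)-3-(3,4,5-trimethoxyphenyl)propane-1,3-dione, via open-chain triketo ester 8 (not isolated)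
Conditions: Mg(OCH3)2 (8 equiv), MeOH, reflux, N2; then cold 1 M aq. HCl
Reagents that add atoms: none
Why: Methoxide adds to the lactone carbonyl of 7 and opens the ring to the magnesium-chelated enolate of ester 8, whose enol-ether double bond, inherited from the pyranone, holds the ester and the polyketone chain cis; the methylene between the two aliphatic ketones (chain C6, the future C4a) then attacks the ester carbonyl (chain C1, the future C5), methoxide leaves again and two enolizations aromatize the carbocycle. The closest known reaction type is the base-induced Claisen recyclization of 6-(2-oxoalkyl)-4-alkoxy-2-pyranones and of 3,5,7-triketo esters to acylphloroglucinols. Ring A closes in a 6-exo-trig mode, the ester carbonyl lying outside the six-membered ring that forms. No stereocentre is created. The step needs Claisen closure to win over aldol closures onto the ketone carbonyls and over retro-Claisen loss of the aroyl group; magnesium chelation should keep the 1,3-diketone units as tight, poorly electrophilic enolates while activating the ester, and the methyl enol ether leaves the ester α-carbon as a non-acidic vinylic CH, so the orsellinate-type aldol lacks its nucleophile. The enol-ether methoxyl survives para to the new acyl group and the two phenols flanking that group are related by symmetry, so whichever one closes ring C in step 4 gives the same flavone.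

Step 4
Reactants: 9 1-(2,6-dihydroxy-4-methoxyphenyl)-3-(3,4,5-trimethoxyphenyl)propane-1,3-dione
Product: 11 corymbosin (5-hydroxy-7-methoxy-2-(3,4,5-trimethoxyphenyl)-4H-chromen-4-one), via 2-hydroxyflavanone hemiketal 10 (not isolated)
Conditions: H2SO4 (cat.), AcOH, 95 °C
Reagents that add atoms: none
Why: Acid promotes attack of one of the two equivalent ortho phenols on the aryl ketone carbon to give hemiketal 10, whose dehydration to the conjugated chromen-4-one is irreversible, while the other phenol stays hydrogen-bonded to the C4 carbonyl as the 5-hydroxyl (the cyclodehydration that ends a Baker–Venkataraman flavone synthesis).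

Compound list
1 | 4-methoxy-6-methyl-2H-pyran-2-one | COc1cc(C)oc(=O)c1 | starting material
2 | N-methoxy-N-methylacetamide | CON(C)C(C)=O | starting material
3 | lithium 4-methoxy-6-methylidene-6H-pyran-2-olate (lithium dienolate of 1, delocalized, drawn O-bound) | C=C1C=C(OC)C=C(O[Li])O1 | intermediate
4 | 4-methoxy-6-(2-oxopropyl)-2H-pyran-2-one | COc1cc(CC(C)=O)oc(=O)c1 | intermediate
5 | methyl 3,4,5-trimethoxybenzoate | COC(=O)c1cc(OC)c(OC)c(OC)c1 | starting material
6 | dilithium dianion of 4 (deprotonated at the ring-side methylene and at the terminal methyl, delocalized, drawn O-bound) | C=C(O[Li])C=C1C=C(OC)C=C(O[Li])O1 | intermediate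
7 | 4-methoxy-6-[2,4-dioxo-4-(3,4,5-trimethoxyphenyl)butyl]-2H-pyran-2-one | COc1cc(CC(=O)CC(=O)c2cc(OC)c(OC)c(OC)c2)oc(=O)c1 | intermediate
8 | methyl (2E)-3-methoxy-5,7,9-trioxo-9-(3,4,5-trimethoxyphenyl)non-2-enoate (present as its magnesium enolate; ester and chain cis on the double bond) | COC(=O)/C=C(OC)\CC(=O)CC(=O)CC(=O)c1cc(OC)c(OC)c(OC)c1 | intermediate
9 | 1-(2,6-dihydroxy-4-methoxyphenyl)-3-(3,4,5-trimethoxyphenyl)propane-1,3-dione | COc1cc(O)c(C(=O)CC(=O)c2cc(OC)c(OC)c(OC)c2)c(O)c1 | intermediate
10 | 2,5-dihydroxy-7-methoxy-2-(3,4,5-trimethoxyphenyl)-2,3-dihydro-4H-chromen-4-one (racemic at C2) | COc1cc(O)c2C(=O)CC(O)(c3cc(OC)c(OC)c(OC)c3)Oc2c1 | intermediate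
11 | corymbosin, 5-hydroxy-7-methoxy-2-(3,4,5-trimethoxyphenyl)-4H-chromen-4-one (no stereocentre) | COc1cc(O)c2c(=O)cc(-c3cc(OC)c(OC)c(OC)c3)oc2c1 | target

Total step count: 4
Longest linear sequence: 4 steps (1 → 4 → 7 → 9 → 11)

Steps most likely to fail

Risk 1, step 3. The open-chain intermediate may close through an aldol mode onto one of the ketone carbonyls, or lose its aroyl group by methoxide-induced retro-Claisen cleavage, before the Claisen closure takes place. The fallback sets out from 4 and returns at 9, and it forms ring A before the aryl ketone exists. Ketone 4 is heated with Mg(OCH3)2 in MeOH, which should open the lactone to methyl (2E)-3-methoxy-5,7-dioxooct-2-enoate F1 (not isolated). This shorter chain has no aryl ketone to attack or to lose, and the same Claisen closure should give 1-(2,6-dihydroxy-4-methoxyphenyl)ethanone F2. F2 is then converted into its polyanion with LiN(SiMe3)2 (4.5 equiv, THF, −78 °C) and C-aroylated with 3,4,5-trimethoxybenzoyl chloride (1 equiv), a one-pot Baker–Venkataraman-type acylation that should deliver diketone 9 directly.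

Risk 2, step 2. The terminal carbanion of 6 may attack the electron-rich ester too slowly, so that proton transfer from the acidic triketone product quenches unreacted dianion and conversion stalls. The fallback sets out from 4 and returns at 7, and it replaces the Claisen acylation by an aldol addition followed by oxidation. Dianion 6, made as before, is treated at −78 °C with 3,4,5-trimethoxybenzaldehyde, a far better electrophile whose aldolate is not acidic, to give racemic 6-[4-hydroxy-2-oxo-4-(3,4,5-trimethoxyphenyl)butyl]-4-methoxy-2H-pyran-2-one F3 after a cold NH4Cl quench. Oxidation of this β-hydroxy ketone with 2-iodoxybenzoic acid (EtOAc, 75 °C) should then give 7.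

Risk 3, step 1. Deprotonation may occur in part on the ring (C3 or C5), and the lithiated pyranone may condense with unreacted 1, so that acetylation of the methyl carbon is not clean. The fallback sets out from 1 and returns at 4, and it avoids any carbanion of the pyranone. Radical bromination of 1 (N-bromosuccinimide, cat. dibenzoyl peroxide, PhCF3, reflux) should give 6-(bromomethyl)-4-methoxy-2H-pyran-2-one F4. Stille coupling of F4 with tributyl(1-ethoxyvinyl)stannane (Pd(PPh3)4, a zerovalent palladium catalyst, toluene, 90 °C) should give the enol ether 6-(2-ethoxyprop-2-en-1-yl)-4-methoxy-2H-pyran-2-one F5. Hydrolysis of F5 with 1 M aq. HCl in THF at room temperature releases ketone 4.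

Further compounds
F1 | step 3 | methyl (2E)-3-methoxy-5,7-dioxooct-2-enoate | COC(=O)/C=C(OC)\CC(=O)CC(C)=O
F2 | step 3 | 1-(2,6-dihydroxy-4-methoxyphenyl)ethanone | COc1cc(O)c(C(C)=O)c(O)c1
F3 | step 2 | 6-[4-hydroxy-2-oxo-4-(3,4,5-trimethoxyphenyl)butyl]-4-methoxy-2H-pyran-2-one (racemic) | COc1cc(CC(=O)CC(O)c2cc(OC)c(OC)c(OC)c2)oc(=O)c1
F4 | step 1 | 6-(bromomethyl)-4-methoxy-2H-pyran-2-one | COc1cc(CBr)oc(=O)c1
F5 | step 1 | 6-(2-ethoxyprop-2-en-1-yl)-4-methoxy-2H-pyran-2-one | CCOC(=C)Cc1cc(OC)cc(=O)o1
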